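**Plan**
1. Numbering (1-benzoxepine): O1, C2 (enol ether carbon), C3 (oxirane C–CH3), C4 (oxirane CH), C5, C5a, C6 (CMe2), C7 (CHBr), C8, C9, C9a (C–CH3 on O1); ring A is the carbocycle, ring B the oxepane.
2. Retrosynthesis of the edge: C2=CHBr goes back to C2=CBr2, C2=CH2 and a lactone C2=O; the oxirane goes back to a C3=C4 alkene; the C3 methyl to a C3–Br bond.
3. Enabling feature: the C2–C3–C4 edge of ring B is the O–C=C unit of a ring-fused dihydropyran with one carbon, C3, set between the two alkene carbons. Cutting C2–C3 and C3–C4 takes C3 out as dibromocarbene and contracts ring B to a six-membered enol ether.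
4. That dihydropyran comes from a δ-lactone, which opens at C5a–C6 and O1–C9a (bromonium-triggered diene cyclisation); the bond α to the ester then leads to geranyl bromide and tert-butyl acetate.
5. Forward: the chain is joined by enolate alkylation; ring A and the six-membered oxacycle close in one cationic cascade; lactone to dihydropyran; carbene addition and ring opening grow six to seven; the C2–C3–C4 edge is then dressed.
6. Stereochemistry: C7 from catalyst-controlled Br+ delivery; C5a/C9a (trans fusion) from the E alkene through a chair–chair transition state; the oxirane from attack anti to the axial C9a methyl; the E bromoalkene from removal of the less hindered bromine of a dibromoalkene.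

Key step: step 5

Assumption: the sense of induction of the chiral catalyst in step 2 is not known for an ester-terminated diene; the antipode that gives the (6S)-bromide is taken as the one used.
Convention: β is the face of the angular methyl group (C9a, or C8a in chromene locants), α the face of the ring-fusion hydrogen; the six-membered oxacycles carry chromene locants.

**Step 1**
Reactants: 1 geranyl bromide; 2 tert-butyl acetate
Product: 4 tert-butyl (4E)-5,9-dimethyldeca-4,8-dienoate, via lithium enolate 3 (not isolated)
Conditions: 2, LiN(i-Pr)2, THF, −78 °C; then 1, DMPU, −78 °C → rt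
Reagents that add atoms: none
Why: Alkylation of a lithium ester enolate with a primary allylic bromide (SN2, no allylic transposition); the E geometry of geranyl bromide is carried over and no stereocentre is formed.

**Step 2**
Reactants: 4 tert-butyl (4E)-5,9-dimethyldeca-4,8-dienoate
Product: 5 trans-fused bromo δ-lactone (4aS,6S,8aS)
Conditions: DBDMH (1.1 equiv), chiral BINOL-derived N-triflyl thiophosphoramide (10 mol %), toluene/CH2Cl2, −90 °C
Reagents that add atoms: 1,3-dibromo-5,5-dimethylhydantoin (DBDMH), CC1(C)N(Br)C(=O)N(Br)C1=O
Why: Proposed new method: the thiophosphoryl sulfur of the catalyst should take Br+ from DBDMH and deliver it to one face of the terminal trisubstituted alkene (this sets C6), the (E)-4,5-alkene attacks the bromonium ion anti through a chair–chair transition state (Br equatorial, H-4a and CH3-8a trans), and the ester carbonyl oxygen closes the lactone on the tertiary cation with loss of tert-butyl as isobutene; the closest known reaction types are the chiral Lewis-base-promoted enantioselective bromo- and iodocyclisation of homogeranyl arenes and geranyl phenols and the racemic bromonium-induced cyclisation of polyene acids and tert-butyl esters to lactones, the new element being an ester oxygen as terminator under chiral Lewis-base control.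

**Step 3**
Reactants: 5 trans-fused bromo δ-lactone
Product: 6 bromo lactol (both anomers)
Conditions: i-Bu2AlH, CH2Cl2, −78 °C
Reagents that add atoms: none
Why: Partial reduction of a lactone to the lactol, the tetrahedral aluminium alkoxide persisting at low temperature until work-up; the alkyl bromide is inert and the new hemiacetal centre is removed in the next step.

**Step 4**
Reactants: 6 bromo lactol
Product: 8 trans-fused bromo dihydropyran (4aS,6S,8aS), via lactol mesylate 7 (not isolated)
Conditions: CH3SO2Cl, NEt3, CH2Cl2, 0 °C → reflux
Reagents that add atoms: none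
Why: Lactol dehydration of the glycal type: the anomeric mesylate ionises to the oxocarbenium ion, which can lose a proton only from C3, giving the cyclic enol ether without touching a ring stereocentre.

**Step 5**
Reactants: 8 trans-fused bromo dihydropyran; 9 bromoform; 10 methanol
Product: 12 3-bromo-2-methoxy-oxepene fused to ring A (both anomers), via dibromocyclopropane 11 (not isolated)
Conditions: CHBr3, 50% aq. NaOH, BnNEt3Cl (cat.), CH2Cl2, 0 °C → rt; then K2CO3, CH3OH, reflux
Reagents that add atoms: bromoform 9, BrC(Br)Br; methanol 10, CO
Why: Dibromocarbene, formed from bromoform by α-elimination under phase transfer, adds in a concerted [2+1] cycloaddition to the enol ether C2=C3 of 8, the only alkene present and an electron-rich one, so the cyclopropane of 11 closes by cheletropic addition. In hot methanol the bromide endo to the pyran ionises while the C–C bond shared by the two rings breaks in a disrotatory two-electron electrocyclic opening; the six-membered ring thereby becomes a seven-membered oxocarbenium/2-bromoallyl cation with a cis ring alkene (ring enlargement, no further ring closed), methanol adds at the acetal carbon and K2CO3 takes up HBr. The closest known reaction type is the dihalocarbene cyclopropanation of glycals and other cyclic enol ethers followed by base- or silver-promoted expansion to 3-halo-2-alkoxy-oxepenes. The only new stereocentre is the acetal carbon, left uncontrolled on purpose because the next step turns it into a carbonyl; both cyclopropane diastereomers have an endo bromide and converge on the same cation. The selectivity required is regiochemical, cleavage of the ring-fusion bond of the cyclopropane and not of an outer bond, and the ring oxygen secures it by stabilising the developing cation as an oxocarbenium ion. The equatorial neopentyl bromide of ring A has neither an antiperiplanar hydrogen nor an open backside and should survive NaOH and K2CO3.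

**Step 6**
Reactants: 12 3-bromo-2-methoxy-oxepene
Product: 14 α-bromo unsaturated ε-lactone, via bromo lactol 13 (not isolated)
Conditions: CrO3, H2SO4, H2O, acetone, 0 °C
Reagents that add atoms: water, O
Why: Jones oxidation of a cyclic allylic methyl acetal: acid hydrolysis gives the lactol, whose hemiacetal C–H is oxidised by chromic acid to the conjugated lactone; the acetal stereocentre is erased and the tertiary C9a–O bond should hold at 0 °C.

**Step 7**
Reactants: 14 α-bromo unsaturated ε-lactone
Product: 15 α-methyl unsaturated ε-lactone
Conditions: Sn(CH3)4, Pd(PPh3)4 (cat.), DMF, 90 °C (sealed tube)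
Reagents that add atoms: tetramethylstannane, C[Sn](C)(C)C
Why: Stille coupling: the C(sp2)–Br bond α to the carbonyl adds to zerovalent palladium far faster than the neopentyl C(sp3)–Br bond of ring A, and methyl transfer from tin followed by reductive elimination installs the C3 methyl.

**Step 8**
Reactants: 15 α-methyl unsaturated ε-lactone
Product: 16 3α,4α-epoxy lactone (3R,4R)
Conditions: dimethyldioxirane, acetone, 0 °C → rt
Reagents that add atoms: dimethyldioxirane, CC1(C)OO1
Why: Electrophilic epoxidation of a trisubstituted enoate by a dioxirane; oxygen should enter from the α-face, anti to the axial C9a methyl that stands over the β-face of ring B, which sets C3 and C4 together (substrate control).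

**Step 9**
Reactants: 16 3α,4α-epoxy lactone
Product: 17 2-methylidene oxepane epoxide
Conditions: (C5H5)2Ti(CH3)2, toluene, 70 °C, dark
Reagents that add atoms: dimethyltitanocene, C[Ti](C)(C1C=CC=C1)C1C=CC=C1
Why: Petasis methylenation: the titanium methylidene formed by loss of methane adds [2+2] to the lactone carbonyl and the oxatitanacyclobutane collapses to the exocyclic enol ether; the reagent is neither basic nor strongly Lewis acidic, so the oxirane and the alkyl bromide should be tolerated and no stereocentre is touched.

**Step 10**
Reactants: 17 2-methylidene oxepane epoxide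
Product: 19 (Z)-2-bromomethylidene oxepane epoxide, via α-bromo ether 18 (not isolated)
Conditions: Br2, CH2Cl2, −78 °C; then DBU, −78 °C → rt
Reagents that add atoms: bromine, BrBr
Why: Bromination–dehydrobromination of an enol ether: Br2 adds through the bromo-oxocarbenium ion and DBU removes HBr from the CH2Br group, the only site with β-hydrogens; sterics should place the bromine on the side of O1, away from the quaternary C3 (Z), a geometry that the next step erases.

**Step 11**
Reactants: 19 (Z)-2-bromomethylidene oxepane epoxide
Product: 21 2-dibromomethylidene oxepane epoxide, via tribromo ether 20 (not isolated)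
Conditions: Br2, CH2Cl2, −78 → 0 °C; then DBU, rt
Reagents that add atoms: bromine, BrBr
Why: Second bromination–dehydrobromination of the now less electron-rich bromo enol ether; the adduct has a single β-hydrogen, so elimination can give only the dibromoalkene.

**Step 12**
Reactants: 21 2-dibromomethylidene oxepane epoxide
Product: 22 target, (2E,3R,4R,5aS,7S,9aS)-7-bromo-2-(bromomethylidene)-3,4-epoxy-3,6,6,9a-tetramethyldecahydro-1-benzoxepine
Conditions: n-Bu3SnH (1.05 equiv), Pd(PPh3)4 (cat.), toluene, rt
Reagents that add atoms: none
Why: Selective hydrogenolysis of a 1,1-dibromoalkene: zerovalent palladium inserts into the less hindered C–Br bond, the one cis to O1 and trans to the quaternary C3, and tin hydride replaces it by hydrogen with retention; the bromine cis to C3 stays, which is the E geometry, and the hindered vinyl bromide left and the ring A alkyl bromide should react much more slowly.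

**Compound list**
1 | geranyl bromide, (2E)-1-bromo-3,7-dimethylocta-2,6-diene | CC(C)=CCC/C(C)=C/CBr | starting material
2 | tert-butyl acetate | CC(=O)OC(C)(C)C | starting material
3 | lithium enolate of tert-butyl acetate | [Li+].[O-]C(=C)OC(C)(C)C | intermediate
4 | tert-butyl (4E)-5,9-dimethyldeca-4,8-dienoate | CC(C)=CCC/C(C)=C/CCC(=O)OC(C)(C)C | intermediate
5 | (4aS,6S,8aS)-6-bromo-5,5,8a-trimethyloctahydro-2H-chromen-2-one (trans-fused, Br equatorial) | CC1(C)[C@@H](Br)CC[C@]2(C)OC(=O)CC[C@@H]12 | intermediate
6 | (4aS,6S,8aS)-6-bromo-5,5,8a-trimethyloctahydro-2H-chromen-2-ol (both anomers) | CC1(C)[C@@H](Br)CC[C@]2(C)OC(O)CC[C@@H]12 | intermediate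
7 | 2-O-methanesulfonate of lactol 6 | CC1(C)[C@@H](Br)CC[C@]2(C)OC(OS(C)(=O)=O)CC[C@@H]12 | intermediate
8 | (4aS,6S,8aS)-6-bromo-5,5,8a-trimethyl-4a,5,6,7,8,8a-hexahydro-4H-chromene | CC1(C)[C@@H](Br)CC[C@]2(C)OC=CC[C@@H]12 | intermediate
9 | bromoform | BrC(Br)Br | starting material
10 | methanol | CO | starting material
11 | 1,1-dibromocyclopropane across C2–C3 of 8 (both cis-fused diastereomers) | CC1(C)[C@@H](Br)CC[C@]2(C)OC3C(C[C@@H]12)C3(Br)Br | intermediate
12 | (5aS,7S,9aS)-3,7-dibromo-2-methoxy-6,6,9a-trimethyl-2,5,5a,6,7,8,9,9a-octahydro-1-benzoxepine (both anomers) | CC1(C)[C@@H](Br)CC[C@]2(C)OC(OC)C(Br)=CC[C@@H]12 | intermediate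
13 | (5aS,7S,9aS)-3,7-dibromo-6,6,9a-trimethyl-2,5,5a,6,7,8,9,9a-octahydro-1-benzoxepin-2-ol | CC1(C)[C@@H](Br)CC[C@]2(C)OC(O)C(Br)=CC[C@@H]12 | intermediate
14 | (5aS,7S,9aS)-3,7-dibromo-6,6,9a-trimethyl-5a,6,7,8,9,9a-hexahydro-1-benzoxepin-2(5H)-one | CC1(C)[C@@H](Br)CC[C@]2(C)OC(=O)C(Br)=CC[C@@H]12 | intermediate
15 | (5aS,7S,9aS)-7-bromo-3,6,6,9a-tetramethyl-5a,6,7,8,9,9a-hexahydro-1-benzoxepin-2(5H)-one | CC1(C)[C@@H](Br)CC[C@]2(C)OC(=O)C(C)=CC[C@@H]12 | intermediate
16 | (3R,4R,5aS,7S,9aS)-7-bromo-3,4-epoxy-3,6,6,9a-tetramethyloctahydro-1-benzoxepin-2-one (oxirane oxygen α) | CC1(C)[C@@H](Br)CC[C@]2(C)OC(=O)[C@]3(C)O[C@@H]3C[C@@H]12 | intermediate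
17 | (3R,4R,5aS,7S,9aS)-7-bromo-3,4-epoxy-3,6,6,9a-tetramethyl-2-methylidenedecahydro-1-benzoxepine | CC1(C)[C@@H](Br)CC[C@]2(C)OC(=C)[C@]3(C)O[C@@H]3C[C@@H]12 | intermediate
18 | 2-bromo-2-(bromomethyl) adduct of 17 (α-bromo ether) | CC1(C)[C@@H](Br)CC[C@]2(C)OC(Br)(CBr)[C@]3(C)O[C@@H]3C[C@@H]12 | intermediate
19 | (2Z,3R,4R,5aS,7S,9aS)-7-bromo-2-(bromomethylidene)-3,4-epoxy-3,6,6,9a-tetramethyldecahydro-1-benzoxepine | CC1(C)[C@@H](Br)CC[C@]2(C)O/C(=C\Br)[C@]3(C)O[C@@H]3C[C@@H]12 | intermediate
20 | 2-bromo-2-(dibromomethyl) adduct of 19 | CC1(C)[C@@H](Br)CC[C@]2(C)OC(Br)(C(Br)Br)[C@]3(C)O[C@@H]3C[C@@H]12 | intermediate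
21 | (3R,4R,5aS,7S,9aS)-7-bromo-2-(dibromomethylidene)-3,4-epoxy-3,6,6,9a-tetramethyldecahydro-1-benzoxepine | CC1(C)[C@@H](Br)CC[C@]2(C)OC(=C(Br)Br)[C@]3(C)O[C@@H]3C[C@@H]12 | intermediate
22 | (2E,3R,4R,5aS,7S,9aS)-7-bromo-2-(bromomethylidene)-3,4-epoxy-3,6,6,9a-tetramethyldecahydro-1-benzoxepine | CC1(C)[C@@H](Br)CC[C@]2(C)O/C(=C/Br)[C@]3(C)O[C@@H]3C[C@@H]12 | target

**Count**
Total steps: 12. Longest linear sequence: 12 steps, from geranyl bromide 1 to 22.

**Steps most likely to fail**

Step 2 (the proposed method). The Br+ transfer may discriminate the two alkene faces too little, or the monocyclic cation may lose a proton before the ester oxygen closes the second ring. The fallback gives up asymmetric catalysis and uses known chemistry. It sets out from 4: racemic cyclisation with Et2SBr·SbBrCl5 (bromodiethylsulfonium bromopentachloroantimonate) in CH3NO2 at −25 °C, an established route from polyene esters and acids to bromo lactones, should give the racemic trans-fused bromolactone F1. Preparative chromatography on a chiral stationary phase (cellulose tris(3,5-dimethylphenylcarbamate)) would then separate the (4aS,6S,8aS) enantiomer, and the route is rejoined at 5.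

Step 8. Oxygen transfer may go to the β-face, or the two faces of the C3=C4 bond may be distinguished poorly. The fallback replaces direct oxygen transfer by a halohydrin sequence, in which the oxirane oxygen ends on the face opposite to the one the electrophile attacks. It sets out from 15: N-bromoacetamide with catalytic HClO4 in aqueous dioxane should give, by reversible bromonium formation and trans-diaxial opening by water, the 3β-bromo-4α-hydroxy lactone F2. K2CO3 in acetone then closes the oxirane by backside displacement of bromide, and the route is rejoined at 16.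

Step 9. The [2+2] addition may not take place at the doubly hindered carbonyl at a temperature the oxirane tolerates, or titanium species may open the oxirane. The fallback is a modified Julia olefination of the lactone, which needs no metal carbene. It sets out from 16: 2-(methylsulfonyl)benzothiazole deprotonated with LiN(SiMe3)2 in THF at −78 °C should add to the carbonyl and give the hemiketal sulfone F3. DBU then triggers the Smiles rearrangement and loss of sulfur dioxide and benzothiazolone to give the exocyclic enol ether, and the route is rejoined at 17.

**Further compounds**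
F1 | step 2 | racemic trans-fused 6-bromo-5,5,8a-trimethyloctahydro-2H-chromen-2-one | CC1(C)[C@@H](Br)CC[C@]2(C)OC(=O)CC[C@@H]12.CC1(C)[C@H](Br)CC[C@@]2(C)OC(=O)CC[C@H]12
F2 | step 8 | (3S,4R,5aS,7S,9aS)-3,7-dibromo-4-hydroxy-3,6,6,9a-tetramethyloctahydro-1-benzoxepin-2-one | CC1(C)[C@@H](Br)CC[C@]2(C)OC(=O)[C@@](C)(Br)[C@H](O)C[C@@H]12
F3 | step 9 | 2-[(1,3-benzothiazol-2-ylsulfonyl)methyl]-2-hydroxy derivative of 16 (hemiketal sulfone) | CC1(C)[C@@H](Br)CC[C@]2(C)OC(O)(CS(=O)(=O)c4nc5ccccc5s4)[C@]3(C)O[C@@H]3C[C@@H]12
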